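**Plan**

- Retrosynthesis: the C3–acyl bond, one carbinol methyl and the prenyl terminus are removed first (acyl chloride, MeMgBr, cross-metathesis). The C6–C7 bond of the cyclopentane is then cut by reversing a 1,2-shift, which leads back to a 7-methylbicyclo[3.3.1]non-7-ene. That bicycle is opened at C3–C4 (Dieckmann), C1–C2 (aldol), C5–allyl (Pd allylation) and C5–C6/C1–C8 (Michael/aldol annulation).
- Forward: the cyclohexenone ring is built first, the 1,3-dione ring is closed onto it to give the bicyclo[3.3.1]nonene, the carbocycle is contracted to the cyclopentane of the bicyclo[3.2.1]octane, and the side chains are finished last.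
- Feature used: the cyclopentane ring C1–C7–C6–C5–C8 carries at C7, next to the methyl bridgehead C1, a two-carbon oxygenated group. The C6–C7 bond plus that acetyl-type carbon is what a 1-methylcyclohexene unit (C1–C8H=C7(Me)–C6–C5–C9, alkene CH on C1) gives when its ring methylene shifts under oxidation.
- Stereochemistry: C5 from ligand-controlled Pd allylation; C1 relayed from C5 in the aldol step and proof-read by the Dieckmann closure, which only the cis isomer can undergo; C7 from exo attack of the iodane followed by an invertive shift; the acyl stereocentre from (R)-2-methylbutanoic acid.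

Key step: step 7

Assumption: the enantiomer of the bisphosphine ligand in step 2 is the one whose palladium complex gives the 1R ester 6 (to be fixed on the first run), and (R)-2-methylbutanoic acid 19 is bought as a single enantiomer.

**Route**

Step 1
Reactants: 1 methyl 3-oxopentanoate; 2 methacrolein (2-methylprop-2-enal)
Product: 4 methyl 3,5-dimethyl-2-oxocyclohex-3-ene-1-carboxylate, via Michael adduct 3 (not isolated)
Conditions: Et3N (cat.), CH2Cl2, 0 °C → rt; then TsOH·H2O (cat.), PhMe, 80 °C
Reagents that add atoms: none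
Why: Base-catalysed Michael addition of the β-keto ester to the enal followed by acid-catalysed intramolecular aldol condensation through the ethyl-ketone methylene (Robinson-type annulation) can close only the six-membered enone, and the two stereocentres of 4 need no control because one is quaternised in step 2 and the other becomes sp2 in step 3.

Step 2
Reactants: 4 methyl 3,5-dimethyl-2-oxocyclohex-3-ene-1-carboxylate; 5 allyl acetate
Product: 6 methyl (1R)-3,5-dimethyl-2-oxo-1-(prop-2-en-1-yl)cyclohex-3-ene-1-carboxylate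
Conditions: [Pd(C3H5)Cl]2 (cat.), N,N′-(cyclohexane-1,2-diyl)bis[2-(diphenylphosphanyl)benzamide] (single enantiomer, cat.), 1,1,3,3-tetramethylguanidine, PhMe, 0 °C
Reagents that add atoms: none
Why: Tsuji–Trost asymmetric allylic alkylation, in which the stabilised β-keto ester enolate attacks the π-allyl complex formed from zerovalent palladium and 5 inside the chiral pocket of the ligand, which should select the enolate face and set the quaternary centre (the later C5 bridgehead) as 1R.

Step 3
Reactants: 6 methyl (1R)-3,5-dimethyl-2-oxo-1-(prop-2-en-1-yl)cyclohex-3-ene-1-carboxylate; 7 acetaldehyde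
Product: 9 methyl (1R,5R)-5-(1-hydroxyethyl)-3,5-dimethyl-6-oxo-1-(prop-2-en-1-yl)cyclohex-3-ene-1-carboxylate, via lithium dienolate 8 (not isolated)
Conditions: LiN(iPr)2, THF, −78 → −20 °C; then MeCHO, −78 °C; AcOH, −78 °C
Reagents that add atoms: none
Why: With the α′ position quaternary the amide base removes the γ-hydrogen to give the extended enolate 8, whose kinetic aldol addition takes place at the α-carbon, moving the alkene out of conjugation and creating the second quaternary centre (the later C1 bridgehead); the ester carbonyl is expected to chelate lithium in the enolate plane, leaving the allyl group pseudo-axial so that the aldehyde adds anti to it, that is cis to the ester, while the carbinol centre is lost in step 4.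

Step 4
Reactants: 9 methyl (1R,5R)-5-(1-hydroxyethyl)-3,5-dimethyl-6-oxo-1-(prop-2-en-1-yl)cyclohex-3-ene-1-carboxylate
Product: 10 methyl (1R,5R)-5-acetyl-3,5-dimethyl-6-oxo-1-(prop-2-en-1-yl)cyclohex-3-ene-1-carboxylate
Conditions: Dess–Martin periodinane, CH2Cl2, rt
Reagents that add atoms: none
Why: Dess–Martin oxidation should convert the hindered secondary alcohol into the methyl ketone under non-basic conditions that do not trigger retro-aldol cleavage.

Step 5
Reactants: 10 methyl (1R,5R)-5-acetyl-3,5-dimethyl-6-oxo-1-(prop-2-en-1-yl)cyclohex-3-ene-1-carboxylate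
Product: 11 (1R,5S)-1,7-dimethyl-5-(prop-2-en-1-yl)bicyclo[3.3.1]non-7-ene-2,4,9-trione
Conditions: KOtBu, THF, 0 °C → rt; 1 M HCl
Reagents that add atoms: none
Why: Dieckmann condensation in which the acetyl enolate, the only enolate available, attacks the cis-disposed ester across the ring ketone (6-exo-trig acyl substitution), and deprotonation of the resulting 1,3-diketone should drive closure of the bicyclo[3.3.1]nonane, whose bridgehead configurations are those already present in 10.

Step 6
Reactants: 11 (1R,5S)-1,7-dimethyl-5-(prop-2-en-1-yl)bicyclo[3.3.1]non-7-ene-2,4,9-trione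
Product: 12 (1R,5S)-2-methoxy-1,7-dimethyl-5-(prop-2-en-1-yl)bicyclo[3.3.1]nona-2,7-diene-4,9-dione
Conditions: Me2SO4, K2CO3, acetone, rt
Reagents that add atoms: dimethyl sulfate, COS(=O)(=O)OC
Why: O-alkylation of the vinylogous acid with a hard methylating agent is expected to favour the oxygen flanked by the smaller methyl bridgehead, and methylation at the other oxygen, the competing event, would be handled by chromatography and hydrolytic recycling to 11.

Step 7
Reactants: 12 (1R,5S)-2-methoxy-1,7-dimethyl-5-(prop-2-en-1-yl)bicyclo[3.3.1]nona-2,7-diene-4,9-dione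
Product: 14 (1R,5S,7R)-7-acetyl-2-methoxy-1-methyl-5-(prop-2-en-1-yl)bicyclo[3.2.1]oct-2-ene-4,8-dione, via dimethyl ketal 13 (not isolated)
Conditions: PhI(OH)OTs, MeOH, 0 °C → rt; then 1 M HCl, THF, 0 °C
Reagents that add atoms: methanol, CO; water, O
Why: The trivalent iodine electrophile should add to the trisubstituted C7=C8 bond at C8 (the CH carbon next to bridgehead C1) while methanol is captured at the methyl-bearing C7 (Markovnikov); in the boat-like conformer of the carbocycle the C6–C7 bond lies anti-periplanar to the C8–I bond, so C6 shifts from C7 to C8 as iodobenzene leaves, and the C7 oxocarbenium ion is trapped as ketal 13 and hydrolysed to the acetyl group. The closest known reaction type is the oxidative ring contraction of cycloalkenes by trivalent iodine or thallium trinitrate in methanol (1-methylcyclohexene to acetylcyclopentane, 1,2-dihydronaphthalenes to indanes). The five-membered ring (C1, C8, C6, C5, C9 of 12) is closed not by cyclisation of a chain but by a suprafacial 1,2-alkyl shift with inversion at the migration terminus C8. The new stereocentre (C7 of 14) is fixed by exo attack of the iodane, the endo face being screened by C2 and C4, which are axial on the carbocycle, together with the invertive shift, which places the acetyl group exo (7R). The step needs chemoselectivity for C7=C8 over the allyl group and the C2=C3 enol ether, and preference for the shift over 1,2-dimethoxylation: the ring alkene is the only trisubstituted, non-conjugated π bond, C3 of the vinylogous ester is a poor nucleophile, the endo methoxy group at C7 disfavours the chair that would lead to substitution, and migration of a bond from C1 is excluded because the cation left there would sit next to the C9 carbonyl with no donor.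

Step 8
Reactants: 14 (1R,5S,7R)-7-acetyl-2-methoxy-1-methyl-5-(prop-2-en-1-yl)bicyclo[3.2.1]oct-2-ene-4,8-dione; 15 2-methylbut-2-ene
Product: 16 (1R,5S,7R)-7-acetyl-2-methoxy-1-methyl-5-(3-methylbut-2-en-1-yl)bicyclo[3.2.1]oct-2-ene-4,8-dione
Conditions: (H2IMes)(PCy3)Cl2Ru=CHPh (second-generation Grubbs catalyst, cat.), excess 15, CH2Cl2, 40 °C
Reagents that add atoms: none
Why: Olefin cross-metathesis of the terminal allyl group with an excess of the trisubstituted partner is the standard way to turn allyl into prenyl, and the enol ether and the ketones are inert to the catalyst.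

Step 9
Reactants: 16 (1R,5S,7R)-7-acetyl-2-methoxy-1-methyl-5-(3-methylbut-2-en-1-yl)bicyclo[3.2.1]oct-2-ene-4,8-dione
Product: 17 (1R,5S,7R)-7-(2-hydroxypropan-2-yl)-2-methoxy-1-methyl-5-(3-methylbut-2-en-1-yl)bicyclo[3.2.1]oct-2-ene-4,8-dione
Conditions: CeCl3, MeMgBr, THF, −78 °C; aq. NH4Cl
Reagents that add atoms: methylmagnesium bromide, C[Mg]Br
Why: 1,2-Addition of the organocerium reagent formed from the Grignard reagent and CeCl3, which is nucleophilic but weakly basic, should take the unhindered methyl ketone without enolisation or epimerisation at C7, while the C8 ketone between two quaternary carbons and the vinylogous ester carbonyl stay untouched.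

Step 10
Reactants: 17 (1R,5S,7R)-7-(2-hydroxypropan-2-yl)-2-methoxy-1-methyl-5-(3-methylbut-2-en-1-yl)bicyclo[3.2.1]oct-2-ene-4,8-dione
Product: 18 (1R,5S,7R)-2-methoxy-1-methyl-5-(3-methylbut-2-en-1-yl)-7-{2-[(trimethylsilyl)oxy]propan-2-yl}bicyclo[3.2.1]oct-2-ene-4,8-dione
Conditions: N-(trimethylsilyl)imidazole, CH2Cl2, rt
Reagents that add atoms: N-(trimethylsilyl)imidazole, C[Si](C)(C)n1ccnc1
Why: Silylation of the tertiary alcohol masks the only acidic proton ahead of the lithiation in step 12.

Step 11
Reactants: 19 (2R)-2-methylbutanoic acid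
Product: 20 (2R)-2-methylbutanoyl chloride
Conditions: (COCl)2, DMF (cat.), CH2Cl2, 0 °C → rt
Reagents that add atoms: oxalyl chloride, ClC(=O)C(=O)Cl
Why: Acyl chloride formation with oxalyl chloride under Vilsmeier-type catalysis runs without base, so the α-stereocentre should not be enolised.

Step 12
Reactants: 18 (1R,5S,7R)-2-methoxy-1-methyl-5-(3-methylbut-2-en-1-yl)-7-{2-[(trimethylsilyl)oxy]propan-2-yl}bicyclo[3.2.1]oct-2-ene-4,8-dione; 20 (2R)-2-methylbutanoyl chloride
Product: 22 (1R,5R,7R)-2-methoxy-1-methyl-3-[(2R)-2-methylbutanoyl]-5-(3-methylbut-2-en-1-yl)-7-{2-[(trimethylsilyl)oxy]propan-2-yl}bicyclo[3.2.1]oct-2-ene-4,8-dione, via vinyllithium 21 (not isolated)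
Conditions: lithium 2,2,6,6-tetramethylpiperidide, THF, −78 °C; then 20, −78 → −40 °C
Reagents that add atoms: none
Why: Deprotonation of the vinylic C3–H, the only acidic position now that both bridgeheads are quaternary, by the hindered lithium amide gives vinyllithium 21, which should be C-acylated by the acid chloride at low temperature without loss of the side-chain configuration.

Step 13
Reactants: 22 (1R,5R,7R)-2-methoxy-1-methyl-3-[(2R)-2-methylbutanoyl]-5-(3-methylbut-2-en-1-yl)-7-{2-[(trimethylsilyl)oxy]propan-2-yl}bicyclo[3.2.1]oct-2-ene-4,8-dione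
Product: 24 (1R,5R,7R)-2-hydroxy-7-(2-hydroxypropan-2-yl)-1-methyl-3-[(2R)-2-methylbutanoyl]-5-(3-methylbut-2-en-1-yl)bicyclo[3.2.1]oct-2-ene-4,8-dione, via silyl ether enol 23 (not isolated)
Conditions: LiCl, DMSO, 120 °C; then 1 M HCl, THF, rt
Reagents that add atoms: none
Why: Chloride attacks the methyl group of the activated enol ether in an SN2 (Krapcho-type) dealkylation to release the enolised triketone, and the dilute acid work-up hydrolyses the silyl ether, with no stereocentre affected.

**Compound list**

1 | methyl 3-oxopentanoate | CCC(=O)CC(=O)OC | starting material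
2 | methacrolein (2-methylprop-2-enal) | CC(=C)C=O | starting material
3 | methyl 2-(2-methyl-3-oxopropyl)-3-oxopentanoate (Michael adduct, stereoisomer mixture) | CCC(=O)C(CC(C)C=O)C(=O)OC | intermediate
4 | methyl 3,5-dimethyl-2-oxocyclohex-3-ene-1-carboxylate (racemic, both diastereomers) | COC(=O)C1CC(C)C=C(C)C1=O | intermediate
5 | allyl acetate (prop-2-en-1-yl acetate) | CC(=O)OCC=C | starting material
6 | methyl (1R)-3,5-dimethyl-2-oxo-1-(prop-2-en-1-yl)cyclohex-3-ene-1-carboxylate (both C5 epimers) | O=C1[C@@](CC=C)(CC(C)C=C1C)C(=O)OC | intermediate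
7 | acetaldehyde | CC=O | starting material
8 | lithium (6R)-6-(methoxycarbonyl)-2,4-dimethyl-6-(prop-2-en-1-yl)cyclohexa-1,3-dien-1-olate | [Li]OC1=C(C)C=C(C)C[C@@]1(CC=C)C(=O)OC | intermediate
9 | methyl (1R,5R)-5-(1-hydroxyethyl)-3,5-dimethyl-6-oxo-1-(prop-2-en-1-yl)cyclohex-3-ene-1-carboxylate (carbinol epimers; hydroxyethyl cis to the ester) | CC(O)[C@@]1(C)C=C(C)C[C@@](CC=C)(C(=O)OC)C1=O | intermediate
10 | methyl (1R,5R)-5-acetyl-3,5-dimethyl-6-oxo-1-(prop-2-en-1-yl)cyclohex-3-ene-1-carboxylate (acetyl cis to the ester) | CC(=O)[C@@]1(C)C=C(C)C[C@@](CC=C)(C(=O)OC)C1=O | intermediate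
11 | (1R,5S)-1,7-dimethyl-5-(prop-2-en-1-yl)bicyclo[3.3.1]non-7-ene-2,4,9-trione (drawn as the triketone; enolised across C2–C4) | C1C(=O)[C@]2(C)C(=O)[C@@](CC=C)(CC(C)=C2)C1=O | intermediate
12 | (1R,5S)-2-methoxy-1,7-dimethyl-5-(prop-2-en-1-yl)bicyclo[3.3.1]nona-2,7-diene-4,9-dione | C1=C(OC)[C@]2(C)C(=O)[C@@](CC=C)(CC(C)=C2)C1=O | intermediate
13 | (1R,5S,7R)-7-(1,1-dimethoxyethyl)-2-methoxy-1-methyl-5-(prop-2-en-1-yl)bicyclo[3.2.1]oct-2-ene-4,8-dione (side chain exo) | C1=C(OC)[C@]2(C)C(=O)[C@@](CC=C)(C[C@H]2C(C)(OC)OC)C1=O | intermediate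
14 | (1R,5S,7R)-7-acetyl-2-methoxy-1-methyl-5-(prop-2-en-1-yl)bicyclo[3.2.1]oct-2-ene-4,8-dione (acetyl exo) | C1=C(OC)[C@]2(C)C(=O)[C@@](CC=C)(C[C@H]2C(C)=O)C1=O | intermediate
15 | 2-methylbut-2-ene | CC=C(C)C | starting material
16 | (1R,5S,7R)-7-acetyl-2-methoxy-1-methyl-5-(3-methylbut-2-en-1-yl)bicyclo[3.2.1]oct-2-ene-4,8-dione | C1=C(OC)[C@]2(C)C(=O)[C@@](CC=C(C)C)(C[C@H]2C(C)=O)C1=O | intermediate
17 | (1R,5S,7R)-7-(2-hydroxypropan-2-yl)-2-methoxy-1-methyl-5-(3-methylbut-2-en-1-yl)bicyclo[3.2.1]oct-2-ene-4,8-dione | C1=C(OC)[C@]2(C)C(=O)[C@@](CC=C(C)C)(C[C@H]2C(C)(C)O)C1=O | intermediate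
18 | (1R,5S,7R)-2-methoxy-1-methyl-5-(3-methylbut-2-en-1-yl)-7-{2-[(trimethylsilyl)oxy]propan-2-yl}bicyclo[3.2.1]oct-2-ene-4,8-dione | C1=C(OC)[C@]2(C)C(=O)[C@@](CC=C(C)C)(C[C@H]2C(C)(C)O[Si](C)(C)C)C1=O | intermediate
19 | (2R)-2-methylbutanoic acid | CC[C@@H](C)C(=O)O | starting material
20 | (2R)-2-methylbutanoyl chloride | CC[C@@H](C)C(=O)Cl | intermediate
21 | 3-lithio derivative of 18 (vinyllithium at C3) | [Li]C1=C(OC)[C@]2(C)C(=O)[C@@](CC=C(C)C)(C[C@H]2C(C)(C)O[Si](C)(C)C)C1=O | intermediate
22 | (1R,5R,7R)-2-methoxy-1-methyl-3-[(2R)-2-methylbutanoyl]-5-(3-methylbut-2-en-1-yl)-7-{2-[(trimethylsilyl)oxy]propan-2-yl}bicyclo[3.2.1]oct-2-ene-4,8-dione | CC[C@@H](C)C(=O)C1=C(OC)[C@]2(C)C(=O)[C@@](CC=C(C)C)(C[C@H]2C(C)(C)O[Si](C)(C)C)C1=O | intermediate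
23 | (1R,5R,7R)-2-hydroxy-1-methyl-3-[(2R)-2-methylbutanoyl]-5-(3-methylbut-2-en-1-yl)-7-{2-[(trimethylsilyl)oxy]propan-2-yl}bicyclo[3.2.1]oct-2-ene-4,8-dione | CC[C@@H](C)C(=O)C1=C(O)[C@]2(C)C(=O)[C@@](CC=C(C)C)(C[C@H]2C(C)(C)O[Si](C)(C)C)C1=O | intermediate
24 | (1R,5R,7R)-2-hydroxy-7-(2-hydroxypropan-2-yl)-1-methyl-3-[(2R)-2-methylbutanoyl]-5-(3-methylbut-2-en-1-yl)bicyclo[3.2.1]oct-2-ene-4,8-dione | CC[C@@H](C)C(=O)C1=C(O)[C@]2(C)C(=O)[C@@](CC=C(C)C)(C[C@H]2C(C)(C)O)C1=O | target

**Step count and risks**

Total step count: 13. Longest linear sequence: 12 steps (steps 1–10, 12 and 13); step 11 is a one-step branch.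

Steps most likely to fail:

1. Step 7. The iodane may be consumed at the allyl group or at the push–pull C2=C3 bond. The methoxy-iodane adduct may also be intercepted by methanol (1,2-dimethoxylation) before C6 shifts, or may stay in the chair conformer in which no ring bond is aligned with the C8–I bond. Fallback (leaves 12, rejoins at 14): the same 1,2-shift is run stepwise as a semipinacol rearrangement. mCPBA (CH2Cl2, 0 °C) should epoxidise only the trisubstituted alkene, on its exo face, to the exo-7,8-epoxide F1. HClO4 (cat.) in aqueous THF opens it at the tertiary C7 to the 7,8-diol F2, in which the C8–O bond is still exo. MsCl/Et3N esterifies the secondary hydroxyl to the 8-mesylate F3. AlEt3 (CH2Cl2, −78 °C) then forms the C7 aluminium alkoxide and C6 migrates to C8 anti to the mesylate, which should give 14 with the same exo acetyl group.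

2. Step 3. The aldehyde may add to the dienolate on the face syn to the allyl group, giving the epimer that cannot bridge in step 5. It may also add at the γ-carbon, or the hindered aldolate may revert before the quench. Fallback (leaves 2 and 5, rejoins at 10): the order in which the two substituents at the future C1 are introduced is reversed, so that the small electrophile comes last. Methyl 3-oxobutanoate F4 replaces 1 in the annulation with 2 to give the enone ester F5. Allylation with 5 as in step 2 gives the (1R)-allyl ester F6. γ-Deprotonation and aldol addition of 7 give the hydroxyethyl ketone F7, which is oxidised to the enolised acetyl diketone F8. C-Methylation of F8 (K2CO3, MeI, acetone) then places the methyl group on the face that electrophiles prefer, which in this scenario is the one anti to the ester, leaving the acetyl group cis to the ester as in 10.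

3. Step 2. The catalyst may discriminate the enolate faces insufficiently, and the mismatched C5-methyl epimer of 4 would make this worse, so that the enantiomeric purity of every later compound suffers. Fallback (leaves 4, rejoins at 6): auxiliary control replaces catalyst control. Condensation of 4 with tert-butyl L-valinate gives the chelated enamino ester F9. Lithiation with LiN(iPr)2 and alkylation with allyl bromide give the α-allyl imine F10, the quaternary centre being set by the valine residue (valinate enantiomer and solvent chosen for the 1R sense). Aqueous acid hydrolysis releases 6 and the auxiliary.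

Further compounds

F1 | step 7 | (1R,5S)-7,8-exo-epoxy-2-methoxy-1,7-dimethyl-5-(prop-2-en-1-yl)bicyclo[3.3.1]non-2-ene-4,9-dione (epoxide oxygen on the C9 face) | C1=C(OC)[C@]2(C)C(=O)[C@@](CC=C)(C[C@@]3(C)O[C@@H]23)C1=O
F2 | step 7 | (1R,5S)-7,8-dihydroxy-2-methoxy-1,7-dimethyl-5-(prop-2-en-1-yl)bicyclo[3.3.1]non-2-ene-4,9-dione (C8 hydroxyl exo, C7 either configuration) | C1=C(OC)[C@]2(C)C(=O)[C@@](CC=C)(CC(C)(O)[C@H]2O)C1=O
F3 | step 7 | (1R,5S)-7-hydroxy-2-methoxy-1,7-dimethyl-4,9-dioxo-5-(prop-2-en-1-yl)bicyclo[3.3.1]non-2-en-8-yl methanesulfonate (mesylate exo) | C1=C(OC)[C@]2(C)C(=O)[C@@](CC=C)(CC(C)(O)[C@H]2OS(C)(=O)=O)C1=O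
F4 | step 3 | methyl 3-oxobutanoate | COC(=O)CC(C)=O
F5 | step 3 | methyl 5-methyl-2-oxocyclohex-3-ene-1-carboxylate (racemic, both diastereomers) | COC(=O)C1CC(C)C=CC1=O
F6 | step 3 | methyl (1R)-5-methyl-2-oxo-1-(prop-2-en-1-yl)cyclohex-3-ene-1-carboxylate | O=C1[C@@](CC=C)(CC(C)C=C1)C(=O)OC
F7 | step 3 | methyl (1R)-5-(1-hydroxyethyl)-3-methyl-6-oxo-1-(prop-2-en-1-yl)cyclohex-3-ene-1-carboxylate | CC(O)C1C=C(C)C[C@@](CC=C)(C(=O)OC)C1=O
F8 | step 3 | methyl (1R)-5-acetyl-3-methyl-6-oxo-1-(prop-2-en-1-yl)cyclohex-3-ene-1-carboxylate (enolised 1,3-diketone) | CC(=O)C1C=C(C)C[C@@](CC=C)(C(=O)OC)C1=O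
F9 | step 2 | methyl 2-{[(2S)-1-tert-butoxy-3-methyl-1-oxobutan-2-yl]amino}-3,5-dimethylcyclohexa-1,3-diene-1-carboxylate | CC(C)[C@H](NC1=C(C(=O)OC)CC(C)C=C1C)C(=O)OC(C)(C)C
F10 | step 2 | methyl (1R)-2-{[(2S)-1-tert-butoxy-3-methyl-1-oxobutan-2-yl]imino}-3,5-dimethyl-1-(prop-2-en-1-yl)cyclohex-3-ene-1-carboxylate | CC(C)[C@H](N=C1C(C)=CC(C)C[C@@]1(CC=C)C(=O)OC)C(=O)OC(C)(C)C
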